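**Retrosynthetic overview**

1. The strategy rests on the chain C3–C2–C(=CH2)–CHO (C3 and C2 of the dihydrofuran ring plus the two carbons of the 2-substituent), which is C1–C4 of L-threonate. Threonate C2–O becomes the O1–C2 aryl ether, threonate C3 becomes the methylene-bearing carbon and C4 the formyl carbon.
2. Endgame: the enal comes from a primary allylic alcohol, the C=CH2 from a ketone at the former threonate C3, and the diol from the dioxolane. The acetate (C3) and the tiglate (side chain) are installed before the sensitive enal exists.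
3. The dihydrofuran ring is the only ring formed. It is closed at C3–C3a by an intramolecular Nozaki–Hiyama–Kishi addition of the aryl iodide to the tethered α-aryloxy aldehyde, which also creates C3 trans to C2.
4. The aldehyde comes from the methyl ester, the O1–C2 bond from a Mitsunobu etherification of the threonate C2–OH (inversion) with 4-hydroxy-3-iodoacetophenone, and the side-chain (R)-carbinol from asymmetric transfer hydrogenation of the aryl ketone.

Key step: step 5

Remark: the SMILES is read as the 2,3-trans isomer (2S,3R) with an (R)-configured tiglate-bearing carbinol; compounds 1 and 2 are taken as purchasable.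

**Route**

Step 1
Reactants: 1 methyl 3,4-O-isopropylidene-L-threonate; 2 1-(4-hydroxy-3-iodophenyl)ethanone
Product: 3 methyl (2S)-2-(4-acetyl-2-iodophenoxy)-2-[(4S)-2,2-dimethyl-1,3-dioxolan-4-yl]acetate
Conditions: PPh3, DIAD, THF, 0 °C → rt
Reagents that add atoms: none
Why: Mitsunobu etherification, in which the acidic phenol (para-acetyl, ortho-iodo) displaces the alkoxyphosphonium of the α-hydroxy ester by SN2, so threonate C2 inverts from R to S and already has the configuration needed at C2 of the benzofuran; the dioxolane stereocentre is untouched.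

Step 2
Reactants: 3 methyl (2S)-2-(4-acetyl-2-iodophenoxy)-2-[(4S)-2,2-dimethyl-1,3-dioxolan-4-yl]acetate
Product: 4 methyl (2S)-2-[(4S)-2,2-dimethyl-1,3-dioxolan-4-yl]-2-{4-[(1R)-1-hydroxyethyl]-2-iodophenoxy}acetate
Conditions: RuCl(p-cymene)[(R,R)-TsDPEN] (1 mol %), HCO2H/Et3N (5:2), EtOAc, 30 °C
Reagents that add atoms: none
Why: Noyori asymmetric transfer hydrogenation of an aryl methyl ketone, in which the (R,R)-diamine ligand is the one that delivers (R)-1-arylethanols (catalyst control), while the ester, acetonide and aryl iodide should not react.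

Step 3
Reactants: 4 methyl (2S)-2-[(4S)-2,2-dimethyl-1,3-dioxolan-4-yl]-2-{4-[(1R)-1-hydroxyethyl]-2-iodophenoxy}acetate
Product: 5 methyl (2S)-2-{4-[(1R)-1-{[tert-butyl(dimethyl)silyl]oxy}ethyl]-2-iodophenoxy}-2-[(4S)-2,2-dimethyl-1,3-dioxolan-4-yl]acetate
Conditions: TBSCl, imidazole, DMF, rt
Reagents that add atoms: tert-butyl(chloro)dimethylsilane (TBSCl), CC(C)(C)[Si](C)(C)Cl
Why: Imidazole-promoted silylation of the only free hydroxyl protects the benzylic carbinol for the hydride and chromium steps without touching any stereocentre.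

Step 4
Reactants: 5 methyl (2S)-2-{4-[(1R)-1-{[tert-butyl(dimethyl)silyl]oxy}ethyl]-2-iodophenoxy}-2-[(4S)-2,2-dimethyl-1,3-dioxolan-4-yl]acetate
Product: 7 (2S)-2-{4-[(1R)-1-{[tert-butyl(dimethyl)silyl]oxy}ethyl]-2-iodophenoxy}-2-[(4S)-2,2-dimethyl-1,3-dioxolan-4-yl]acetaldehyde, via aluminium hemiacetal 6 (not isolated)
Conditions: i-Bu2AlH (1.1 equiv), CH2Cl2, −78 °C; MeOH, then aq. potassium sodium tartrate
Reagents that add atoms: none
Why: Partial ester reduction with i-Bu2AlH, in which the α-aryloxy, β-alkoxy ester gives a chelated tetrahedral aluminium hemiacetal that is stable at −78 °C and releases the aldehyde only on work-up, so over-reduction is avoided; the aldehyde is to be used crude so that its α-stereocentre does not epimerise.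

Step 5
Reactants: 7 (2S)-2-{4-[(1R)-1-{[tert-butyl(dimethyl)silyl]oxy}ethyl]-2-iodophenoxy}-2-[(4S)-2,2-dimethyl-1,3-dioxolan-4-yl]acetaldehyde
Product: 10 (2R,3R)-5-[(1R)-1-{[tert-butyl(dimethyl)silyl]oxy}ethyl]-2-[(4S)-2,2-dimethyl-1,3-dioxolan-4-yl]-2,3-dihydro-1-benzofuran-3-ol, via arylchromium dichloride 8 (not isolated), via chromium alkoxide 9 (not isolated)
Conditions: CrCl2 (5 equiv), NiCl2 (2 mol %), degassed DMF (0.02 M), rt; aq. work-up
Reagents that add atoms: none
Why: Zerovalent nickel, generated from NiCl2 by CrCl2, inserts into the aryl C–I bond, the aryl group passes to trivalent chromium to give 8, and 8 adds to the tethered aldehyde to give alkoxide 9, which water hydrolyses. The closest known reaction type is the intramolecular Nozaki–Hiyama–Kishi coupling of ortho-iodoaryl ethers with aldehydes. The dihydrofuran ring closes in a 5-exo-trig mode as C3a attacks the carbonyl carbon and forms the C3–C3a bond. The new C3 stereocentre is set by substrate control from the adjacent C2 centre: in the envelope-like transition state the dioxolanyl group and the chromium-bound oxygen should take opposite faces, giving the 2,3-trans (2R,3R) alcohol. The step needs this trans selectivity and an intact α-aryloxy stereocentre; the bulk of the dioxolanyl group, DMF as a strongly coordinating solvent that disfavours a chromium chelate between the carbonyl and dioxolane oxygens, and the neutral, non-enolising conditions should secure both.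

Step 6
Reactants: 10 (2R,3R)-5-[(1R)-1-{[tert-butyl(dimethyl)silyl]oxy}ethyl]-2-[(4S)-2,2-dimethyl-1,3-dioxolan-4-yl]-2,3-dihydro-1-benzofuran-3-ol
Product: 11 (2R,3R)-5-[(1R)-1-{[tert-butyl(dimethyl)silyl]oxy}ethyl]-2-[(4S)-2,2-dimethyl-1,3-dioxolan-4-yl]-2,3-dihydro-1-benzofuran-3-yl acetate
Conditions: Ac2O, pyridine, DMAP (cat.), CH2Cl2, 0 °C → rt
Reagents that add atoms: acetic anhydride, CC(=O)OC(C)=O
Why: DMAP-catalysed acyl transfer to the secondary benzylic alcohol, which leaves the C3–O bond intact and so retains the C3 configuration.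

Step 7
Reactants: 11 (2R,3R)-5-[(1R)-1-{[tert-butyl(dimethyl)silyl]oxy}ethyl]-2-[(4S)-2,2-dimethyl-1,3-dioxolan-4-yl]-2,3-dihydro-1-benzofuran-3-yl acetate
Product: 12 (2R,3R)-2-[(4S)-2,2-dimethyl-1,3-dioxolan-4-yl]-5-[(1R)-1-hydroxyethyl]-2,3-dihydro-1-benzofuran-3-yl acetate
Conditions: TBAF, AcOH (1:1), THF, 0 °C → rt
Reagents that add atoms: none
Why: Fluoride-mediated desilylation of the only silyl ether, buffered with acetic acid so that the C3 acetate is neither cleaved nor moved and the carbinol C–O bond stays intact.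

Step 8
Reactants: 12 (2R,3R)-2-[(4S)-2,2-dimethyl-1,3-dioxolan-4-yl]-5-[(1R)-1-hydroxyethyl]-2,3-dihydro-1-benzofuran-3-yl acetate
Product: 13 (1R)-1-[(2R,3R)-3-(acetyloxy)-2-[(4S)-2,2-dimethyl-1,3-dioxolan-4-yl]-2,3-dihydro-1-benzofuran-5-yl]ethyl (2E)-2-methylbut-2-enoate
Conditions: tigloyl chloride, Et3N, DMAP (cat.), CH2Cl2, 0 °C → rt
Reagents that add atoms: (2E)-2-methylbut-2-enoyl chloride (tigloyl chloride), C/C=C(\C)C(Cl)=O
Why: DMAP-catalysed esterification with the acid chloride acylates the only free hydroxyl with retention at the carbinol carbon, and the thermodynamically preferred E geometry of the tiglate should persist.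

Step 9
Reactants: 13 (1R)-1-[(2R,3R)-3-(acetyloxy)-2-[(4S)-2,2-dimethyl-1,3-dioxolan-4-yl]-2,3-dihydro-1-benzofuran-5-yl]ethyl (2E)-2-methylbut-2-enoate
Product: 14 (1R)-1-[(2S,3R)-3-(acetyloxy)-2-[(1S)-1,2-dihydroxyethyl]-2,3-dihydro-1-benzofuran-5-yl]ethyl (2E)-2-methylbut-2-enoate
Conditions: AcOH/H2O (4:1), 35 °C
Reagents that add atoms: none
Why: Acid-catalysed acetal hydrolysis of the terminal isopropylidene acetal, the most acid-labile group present, with an acid too weak to ionise the two benzylic esters.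

Step 10
Reactants: 14 (1R)-1-[(2S,3R)-3-(acetyloxy)-2-[(1S)-1,2-dihydroxyethyl]-2,3-dihydro-1-benzofuran-5-yl]ethyl (2E)-2-methylbut-2-enoate
Product: 15 (1R)-1-[(2S,3R)-3-(acetyloxy)-2-[(1S)-2-{[tert-butyl(dimethyl)silyl]oxy}-1-hydroxyethyl]-2,3-dihydro-1-benzofuran-5-yl]ethyl (2E)-2-methylbut-2-enoate
Conditions: TBSCl (1.1 equiv), imidazole, CH2Cl2, 0 °C
Reagents that add atoms: tert-butyl(chloro)dimethylsilane (TBSCl), CC(C)(C)[Si](C)(C)Cl
Why: Sterically controlled monosilylation, in which the primary hydroxyl reacts well ahead of the hindered secondary one flanked by the ring.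

Step 11
Reactants: 15 (1R)-1-[(2S,3R)-3-(acetyloxy)-2-[(1S)-2-{[tert-butyl(dimethyl)silyl]oxy}-1-hydroxyethyl]-2,3-dihydro-1-benzofuran-5-yl]ethyl (2E)-2-methylbut-2-enoate
Product: 16 (1R)-1-[(2R,3R)-3-(acetyloxy)-2-({[tert-butyl(dimethyl)silyl]oxy}acetyl)-2,3-dihydro-1-benzofuran-5-yl]ethyl (2E)-2-methylbut-2-enoate
Conditions: Dess–Martin periodinane, CH2Cl2, 0 °C → rt
Reagents that add atoms: none
Why: Dess–Martin oxidation of the secondary alcohol runs without base, so the β-acetoxy ketone should neither lose acetic acid by an E1cB path nor epimerise at C2; the ketone is to be carried on at once.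

Step 12
Reactants: 16 (1R)-1-[(2R,3R)-3-(acetyloxy)-2-({[tert-butyl(dimethyl)silyl]oxy}acetyl)-2,3-dihydro-1-benzofuran-5-yl]ethyl (2E)-2-methylbut-2-enoate
Product: 17 (1R)-1-[(2S,3R)-3-(acetyloxy)-2-(3-{[tert-butyl(dimethyl)silyl]oxy}prop-1-en-2-yl)-2,3-dihydro-1-benzofuran-5-yl]ethyl (2E)-2-methylbut-2-enoate
Conditions: Zn, CH2Br2, TiCl4 (pre-formed reagent), THF/CH2Cl2, 0 °C → rt
Reagents that add atoms: dibromomethane, BrCBr
Why: Takai–Lombardo methylenation, whose zinc/titanium methylene reagent is non-basic and selective for ketones over esters, so the enolisable ketone should be converted to the 1,1-disubstituted alkene without touching the acetate, the tiglate or C2.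

Step 13
Reactants: 17 (1R)-1-[(2S,3R)-3-(acetyloxy)-2-(3-{[tert-butyl(dimethyl)silyl]oxy}prop-1-en-2-yl)-2,3-dihydro-1-benzofuran-5-yl]ethyl (2E)-2-methylbut-2-enoate
Product: 18 (1R)-1-[(2S,3R)-3-(acetyloxy)-2-(3-hydroxyprop-1-en-2-yl)-2,3-dihydro-1-benzofuran-5-yl]ethyl (2E)-2-methylbut-2-enoate
Conditions: HF·pyridine, pyridine, THF, 0 °C → rt
Reagents that add atoms: none
Why: Desilylation of the primary allylic silyl ether with buffered HF·pyridine avoids basic fluoride, so neither ester should migrate or cleave.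

Step 14
Reactants: 18 (1R)-1-[(2S,3R)-3-(acetyloxy)-2-(3-hydroxyprop-1-en-2-yl)-2,3-dihydro-1-benzofuran-5-yl]ethyl (2E)-2-methylbut-2-enoate
Product: 19 (1R)-1-[(2S,3R)-3-(acetyloxy)-2-(3-oxoprop-1-en-2-yl)-2,3-dihydro-1-benzofuran-5-yl]ethyl (2E)-2-methylbut-2-enoate
Conditions: MnO2 (activated), CH2Cl2, rt
Reagents that add atoms: none
Why: Allylic oxidation with MnO2 is heterogeneous, neutral and stops at the aldehyde, so the enal should form as the last operation without disturbing the esters or the C2 and C3 centres.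

**Compound list**

1 | methyl (2R)-2-[(4S)-2,2-dimethyl-1,3-dioxolan-4-yl]-2-hydroxyacetate (methyl 3,4-O-isopropylidene-L-threonate) | COC(=O)[C@H](O)[C@@H]1COC(C)(C)O1 | starting material
2 | 1-(4-hydroxy-3-iodophenyl)ethanone | CC(=O)c1ccc(O)c(I)c1 | starting material
3 | methyl (2S)-2-(4-acetyl-2-iodophenoxy)-2-[(4S)-2,2-dimethyl-1,3-dioxolan-4-yl]acetate | COC(=O)[C@@H](Oc1ccc(C(C)=O)cc1I)[C@@H]1COC(C)(C)O1 | intermediate
4 | methyl (2S)-2-[(4S)-2,2-dimethyl-1,3-dioxolan-4-yl]-2-{4-[(1R)-1-hydroxyethyl]-2-iodophenoxy}acetate | COC(=O)[C@@H](Oc1ccc([C@@H](C)O)cc1I)[C@@H]1COC(C)(C)O1 | intermediate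
5 | methyl (2S)-2-{4-[(1R)-1-{[tert-butyl(dimethyl)silyl]oxy}ethyl]-2-iodophenoxy}-2-[(4S)-2,2-dimethyl-1,3-dioxolan-4-yl]acetate | COC(=O)[C@@H](Oc1ccc([C@@H](C)O[Si](C)(C)C(C)(C)C)cc1I)[C@@H]1COC(C)(C)O1 | intermediate
6 | {(2S)-2-{4-[(1R)-1-{[tert-butyl(dimethyl)silyl]oxy}ethyl]-2-iodophenoxy}-2-[(4S)-2,2-dimethyl-1,3-dioxolan-4-yl]-1-methoxyethoxy}bis(2-methylpropyl)aluminium (aluminium hemiacetal, either configuration at the hemiacetal carbon) | COC(O[Al](CC(C)C)CC(C)C)[C@@H](Oc1ccc([C@@H](C)O[Si](C)(C)C(C)(C)C)cc1I)[C@@H]1COC(C)(C)O1 | intermediate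
7 | (2S)-2-{4-[(1R)-1-{[tert-butyl(dimethyl)silyl]oxy}ethyl]-2-iodophenoxy}-2-[(4S)-2,2-dimethyl-1,3-dioxolan-4-yl]acetaldehyde | O=C[C@@H](Oc1ccc([C@@H](C)O[Si](C)(C)C(C)(C)C)cc1I)[C@@H]1COC(C)(C)O1 | intermediate
8 | dichloro{5-[(1R)-1-{[tert-butyl(dimethyl)silyl]oxy}ethyl]-2-{[(1S)-1-[(4S)-2,2-dimethyl-1,3-dioxolan-4-yl]-2-oxoethyl]oxy}phenyl}chromium (arylchromium dichloride, trivalent chromium, DMF ligands omitted) | O=C[C@@H](Oc1ccc([C@@H](C)O[Si](C)(C)C(C)(C)C)cc1[Cr](Cl)Cl)[C@@H]1COC(C)(C)O1 | intermediate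
9 | dichlorochromium alkoxide of 10 (trivalent chromium, DMF ligands omitted) | C[C@@H](O[Si](C)(C)C(C)(C)C)c1ccc2O[C@@H]([C@@H]3COC(C)(C)O3)[C@H](O[Cr](Cl)Cl)c2c1 | intermediate
10 | (2R,3R)-5-[(1R)-1-{[tert-butyl(dimethyl)silyl]oxy}ethyl]-2-[(4S)-2,2-dimethyl-1,3-dioxolan-4-yl]-2,3-dihydro-1-benzofuran-3-ol | C[C@@H](O[Si](C)(C)C(C)(C)C)c1ccc2O[C@@H]([C@@H]3COC(C)(C)O3)[C@H](O)c2c1 | intermediate
11 | (2R,3R)-5-[(1R)-1-{[tert-butyl(dimethyl)silyl]oxy}ethyl]-2-[(4S)-2,2-dimethyl-1,3-dioxolan-4-yl]-2,3-dihydro-1-benzofuran-3-yl acetate | C[C@@H](O[Si](C)(C)C(C)(C)C)c1ccc2O[C@@H]([C@@H]3COC(C)(C)O3)[C@H](OC(C)=O)c2c1 | intermediate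
12 | (2R,3R)-2-[(4S)-2,2-dimethyl-1,3-dioxolan-4-yl]-5-[(1R)-1-hydroxyethyl]-2,3-dihydro-1-benzofuran-3-yl acetate | C[C@@H](O)c1ccc2O[C@@H]([C@@H]3COC(C)(C)O3)[C@H](OC(C)=O)c2c1 | intermediate
13 | (1R)-1-[(2R,3R)-3-(acetyloxy)-2-[(4S)-2,2-dimethyl-1,3-dioxolan-4-yl]-2,3-dihydro-1-benzofuran-5-yl]ethyl (2E)-2-methylbut-2-enoate | C[C@@H](OC(=O)/C(C)=C/C)c1ccc2O[C@@H]([C@@H]3COC(C)(C)O3)[C@H](OC(C)=O)c2c1 | intermediate
14 | (1R)-1-[(2S,3R)-3-(acetyloxy)-2-[(1S)-1,2-dihydroxyethyl]-2,3-dihydro-1-benzofuran-5-yl]ethyl (2E)-2-methylbut-2-enoate | C[C@@H](OC(=O)/C(C)=C/C)c1ccc2O[C@@H]([C@@H](O)CO)[C@H](OC(C)=O)c2c1 | intermediate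
15 | (1R)-1-[(2S,3R)-3-(acetyloxy)-2-[(1S)-2-{[tert-butyl(dimethyl)silyl]oxy}-1-hydroxyethyl]-2,3-dihydro-1-benzofuran-5-yl]ethyl (2E)-2-methylbut-2-enoate | C[C@@H](OC(=O)/C(C)=C/C)c1ccc2O[C@@H]([C@@H](O)CO[Si](C)(C)C(C)(C)C)[C@H](OC(C)=O)c2c1 | intermediate
16 | (1R)-1-[(2R,3R)-3-(acetyloxy)-2-({[tert-butyl(dimethyl)silyl]oxy}acetyl)-2,3-dihydro-1-benzofuran-5-yl]ethyl (2E)-2-methylbut-2-enoate | C[C@@H](OC(=O)/C(C)=C/C)c1ccc2O[C@@H](C(=O)CO[Si](C)(C)C(C)(C)C)[C@H](OC(C)=O)c2c1 | intermediate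
17 | (1R)-1-[(2S,3R)-3-(acetyloxy)-2-(3-{[tert-butyl(dimethyl)silyl]oxy}prop-1-en-2-yl)-2,3-dihydro-1-benzofuran-5-yl]ethyl (2E)-2-methylbut-2-enoate | C=C(CO[Si](C)(C)C(C)(C)C)[C@@H]1Oc2ccc([C@@H](C)OC(=O)/C(C)=C/C)cc2[C@H]1OC(C)=O | intermediate
18 | (1R)-1-[(2S,3R)-3-(acetyloxy)-2-(3-hydroxyprop-1-en-2-yl)-2,3-dihydro-1-benzofuran-5-yl]ethyl (2E)-2-methylbut-2-enoate | C=C(CO)[C@@H]1Oc2ccc([C@@H](C)OC(=O)/C(C)=C/C)cc2[C@H]1OC(C)=O | intermediate
19 | (1R)-1-[(2S,3R)-3-(acetyloxy)-2-(3-oxoprop-1-en-2-yl)-2,3-dihydro-1-benzofuran-5-yl]ethyl (2E)-2-methylbut-2-enoate (CNP0294391.1) | C=C(C=O)[C@@H]1Oc2ccc([C@@H](C)OC(=O)/C(C)=C/C)cc2[C@H]1OC(C)=O | target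

**Step count and risks**

Total step count: 14. Longest linear sequence: 14 steps (1 and 2 to 19).

Steps most likely to fail:

1. Step 5 (ring closure). The addition may show poor facial selectivity, or chelation of chromium to the dioxolane oxygen may steer it toward the 2,3-cis alcohol. Fallback: the C3 configuration is then set by SN2 inversion instead of by the addition itself. Setting out from 7, the closure is run as before and the cis alcohol (2R,3S)-5-[(1R)-1-{[tert-butyl(dimethyl)silyl]oxy}ethyl]-2-[(4S)-2,2-dimethyl-1,3-dioxolan-4-yl]-2,3-dihydro-1-benzofuran-3-ol F1 is separated. A Mitsunobu reaction of F1 with acetic acid (PPh3, DIAD, THF, 0 °C) should deliver acetate from the face opposite the dioxolanyl group and give the trans acetate directly, so the route is rejoined at 11 and step 6 is not needed for this material.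

2. Step 12 (methylenation). The β-acetoxy ketone 16 may lose acetic acid to the aromatic benzofuran before methylenation is complete, or the titanium reagent may ionise the benzylic acetate. Fallback: a Peterson sequence that replaces the zinc/titanium reagent by a low-temperature 1,2-addition. Setting out from 16, Me3SiCH2MgCl with CeCl3 in THF at −78 °C (a weakly basic organocerium reagent that prefers ketones to esters) should give the β-hydroxysilane (1R)-1-[(2R,3R)-3-(acetyloxy)-2-[1-{[tert-butyl(dimethyl)silyl]oxy}-2-hydroxy-3-(trimethylsilyl)propan-2-yl]-2,3-dihydro-1-benzofuran-5-yl]ethyl (2E)-2-methylbut-2-enoate F2 as a mixture of carbinol epimers. HF·pyridine in THF should then bring about the acid-induced elimination of both epimers to the same alkene and remove the primary silyl ether in the same flask, so the route is rejoined at 18.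

3. Step 1 (etherification). The hindered, β-oxygenated α-hydroxy ester may react slowly with the ortho-substituted phenol, so that elimination or hydrazide alkylation competes with the displacement. Fallback: activation and displacement are separated. Setting out from 1, Tf2O and pyridine in CH2Cl2 at −20 °C should give the triflate methyl (2R)-2-[(4S)-2,2-dimethyl-1,3-dioxolan-4-yl]-2-{[(trifluoromethyl)sulfonyl]oxy}acetate F3. The phenoxide of 2 (K2CO3, MeCN, 0 °C → rt) should displace the triflate with clean inversion, as α-triflyloxy esters do, so the route is rejoined at 3.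

**Further compounds**

F1 | step 5 | (2R,3S)-5-[(1R)-1-{[tert-butyl(dimethyl)silyl]oxy}ethyl]-2-[(4S)-2,2-dimethyl-1,3-dioxolan-4-yl]-2,3-dihydro-1-benzofuran-3-ol | C[C@@H](O[Si](C)(C)C(C)(C)C)c1ccc2O[C@@H]([C@@H]3COC(C)(C)O3)[C@@H](O)c2c1
F2 | step 12 | (1R)-1-[(2R,3R)-3-(acetyloxy)-2-[1-{[tert-butyl(dimethyl)silyl]oxy}-2-hydroxy-3-(trimethylsilyl)propan-2-yl]-2,3-dihydro-1-benzofuran-5-yl]ethyl (2E)-2-methylbut-2-enoate (both carbinol epimers) | C[C@@H](OC(=O)/C(C)=C/C)c1ccc2O[C@@H](C(O)(C[Si](C)(C)C)CO[Si](C)(C)C(C)(C)C)[C@H](OC(C)=O)c2c1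
F3 | step 1 | methyl (2R)-2-[(4S)-2,2-dimethyl-1,3-dioxolan-4-yl]-2-{[(trifluoromethyl)sulfonyl]oxy}acetate | COC(=O)[C@H](OS(=O)(=O)C(F)(F)F)[C@@H]1COC(C)(C)O1
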